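**Retrosynthetic overview**

- The strategy rests on the acyclic side chain, numbered from the arene as C1' (ArCH2), C2'=C3'(CH3), C4'(OAc), C5'H2, C6'=C7'(CH3)2. Its only stereocentre, C4', is bonded directly to the methyl-bearing alkene carbon C3'.
- Key disconnection C3'–C4': C4' enters as a sparteine-lithiated carbamate carbanion and C3' as the boron-bearing carbon of a geometrically defined alkenyl pinacol boronate. A 1,2-metallate shift joins them, and C–B oxidation then gives the (R)-allylic alcohol.
- The alkenyl boronate comes from cross-metathesis (C2'=C3') of an allylarene with isopropenyl pinacol boronate. The allyl group (aryl–C1' bond) comes from an aromatic Claisen rearrangement of 4-(allyloxy)benzaldehyde, with the aldehyde masked as a dioxolane.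
- End game: acetal hydrolysis, Knoevenagel–Doebner condensation to the (E)-acrylic acid, then O-acetylation.
- Rings: no ring of the target is formed. The benzene ring is bought, and the dioxolane is a temporary protecting ring made in step 3 and opened in step 8.

Key step: step 6

**Route**

Step 1
Reactants: 1 4-(allyloxy)benzaldehyde
Product: 3 3-allyl-4-hydroxybenzaldehyde, via Claisen dienone 2 (not isolated)
Conditions: PhNEt2, 200 °C, argon
Reagents that add atoms: none
Why: Aromatic Claisen rearrangement, in which the aryl allyl ether undergoes a thermal [3,3]-sigmatropic shift to the ortho carbon (the para position carries the formyl group) and the dienone 2 tautomerises to the phenol, so that the aryl–C1' bond is made.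

Step 2
Reactants: 3 3-allyl-4-hydroxybenzaldehyde
Product: 4 3-allyl-4-methoxybenzaldehyde
Conditions: MeI, K2CO3, acetone, reflux
Reagents that add atoms: iodomethane, SMILES CI
Why: Williamson ether synthesis by SN2 attack of the phenoxide on MeI, with no other acidic or nucleophilic site in 3.

Step 3
Reactants: 4 3-allyl-4-methoxybenzaldehyde
Product: 5 2-(3-allyl-4-methoxyphenyl)-1,3-dioxolane
Conditions: HOCH2CH2OH, p-TsOH·H2O (cat.), toluene, reflux, Dean–Stark
Reagents that add atoms: ethylene glycol, SMILES OCCO
Why: Acid-catalysed acetalisation driven by azeotropic removal of water, which shields the aldehyde from the organolithium and from the allylic boronate that arise in step 6.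

Step 4
Reactants: 5 2-(3-allyl-4-methoxyphenyl)-1,3-dioxolane; 6 isopropenylboronic acid pinacol ester (4,4,5,5-tetramethyl-2-(prop-1-en-2-yl)-1,3,2-dioxaborolane)
Product: 7 (Z)-alkenyl boronate 2-[(Z)-4-[5-(1,3-dioxolan-2-yl)-2-methoxyphenyl]but-2-en-2-yl]-4,4,5,5-tetramethyl-1,3,2-dioxaborolane (ArCH2 trans to boron and cis to methyl)
Conditions: 6 (3 equiv), second-generation Grubbs catalyst RuCl2(=CHPh)(H2IMes)(PCy3) (5 mol %), 1,4-benzoquinone (10 mol %), CH2Cl2, 40 °C
Reagents that add atoms: none
Why: Olefin cross-metathesis of the terminal allylarene with the 1,1-disubstituted vinyl boronate, which does not homodimerise, is driven by loss of ethylene and is a known route to trisubstituted alkenyl pinacol boronates, with the new substituent expected trans to the boronate and cis to methyl (Z, because methyl outranks boron), as with methacrylate-type partners.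

Step 5
Reactants: 8 4-methylpent-3-en-1-ol
Product: 9 4-methylpent-3-en-1-yl N,N-diisopropylcarbamate
Conditions: i-Pr2NCOCl, Et3N, CH2Cl2, reflux
Reagents that add atoms: N,N-diisopropylcarbamoyl chloride, SMILES CC(C)N(C(C)C)C(=O)Cl
Why: Carbamoylation of the primary alcohol by nucleophilic acyl substitution installs the hindered carbamate that directs and stabilises the α-lithiation and later serves as the leaving group.

Step 6
Reactants: 9 4-methylpent-3-en-1-yl N,N-diisopropylcarbamate; 7 (Z)-alkenyl boronate
Product: 12 (R)-allylic boronate 2-[(2E,4R)-1-[5-(1,3-dioxolan-2-yl)-2-methoxyphenyl]-3,7-dimethylocta-2,6-dien-4-yl]-4,4,5,5-tetramethyl-1,3,2-dioxaborolane, via lithiated carbamate 10 (not isolated), via boronate complex 11 (not isolated)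
Conditions: 9 (1.3 equiv), (–)-sparteine (1.3 equiv), s-BuLi (1.25 equiv), Et2O, –78 °C, 5 h; then 7 (1.0 equiv), –78 °C, 1 h; then MgBr2·OEt2 (1.5 equiv), –78 °C to 35 °C, 16 h; pH 7 buffer work-up, short silica plug
Reagents that add atoms: none
Why: s-BuLi complexed by (–)-sparteine removes the pro-S hydrogen next to the carbamate oxygen of 9 to give the configurationally stable (S)-organolithium 10, which attacks the empty p orbital on boron of 7 with retention at carbon to give the ate complex 11; on warming with MgBr2 the 1-methylalkenyl group shifts from boron to C4' antiperiplanar to the departing carbamate (1,2-metallate rearrangement), and this forms the C3'–C4' bond. The closest known reaction type is the lithiation–borylation of sparteine-lithiated O-alkyl carbamates with alkenyl pinacol boronates, a stereospecific Matteson-type homologation that is known to give α-substituted allylic boronates. No ring is closed in this step. The new stereocentre C4' is set by the chiral diamine in the deprotonation and is then passed on stereospecifically, with retention in the borylation and inversion in the migration, so that 12 should be (R); the alkene geometry of 7 is kept because the sp2 carbon migrates with retention. The step needs enantioselectivity at C4' and attack at boron in preference to deprotonation of the allylic and benzylic C1' methylene: the first is secured by the carbamate-directed sparteine complex at –78 °C, the second by fast ate-complex formation at –78 °C and by keeping s-BuLi below the amount of 9, while the dioxolane and the methoxyarene are inert to the organolithium and aryl dioxolanes tolerate ethereal magnesium halides.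

Step 7
Reactants: 12 (R)-allylic boronate
Product: 13 (2E,4R)-1-[5-(1,3-dioxolan-2-yl)-2-methoxyphenyl]-3,7-dimethylocta-2,6-dien-4-ol
Conditions: 2 M NaOH aq, 30% H2O2, THF, 0 °C to rt
Reagents that add atoms: hydrogen peroxide, SMILES OO
Why: Oxidation of the carbon–boron bond, in which hydroperoxide adds to boron and C4' shifts from boron to oxygen with retention of configuration, so the (R)-boronate gives the (R)-alcohol while the acetal and both trisubstituted alkenes are inert to alkaline peroxide.

Step 8
Reactants: 13 (R)-allylic alcohol with the dioxolane intact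
Product: 14 3-[(2E,4R)-4-hydroxy-3,7-dimethylocta-2,6-dien-1-yl]-4-methoxybenzaldehyde
Conditions: PPTS (0.2 equiv), THF–H2O (4:1), 45 °C
Reagents that add atoms: water, SMILES O
Why: Acid-catalysed acetal hydrolysis, made easy by the para-methoxy group that stabilises the oxocarbenium ion, so that a weak acid suffices and the secondary allylic alcohol should not ionise.

Step 9
Reactants: 14 (R)-hydroxy aldehyde; 15 malonic acid
Product: 17 (E)-3-{3-[(2E,4R)-4-hydroxy-3,7-dimethylocta-2,6-dien-1-yl]-4-methoxyphenyl}prop-2-enoic acid, via arylidene malonic acid 16 (not isolated)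
Conditions: 15 (3 equiv), pyridine, piperidine (0.1 equiv), 90 °C; aq. citric acid work-up
Reagents that add atoms: none
Why: Knoevenagel condensation in the Doebner modification, in which the arylidene malonic acid 16 loses CO2 in hot pyridine to give the thermodynamically favoured (E)-cinnamic acid, while the free allylic alcohol and C4' are untouched by the weakly basic medium.

Step 10
Reactants: 17 (R)-hydroxy cinnamic acid
Product: 19 (E)-3-{3-[(2E,4R)-4-acetoxy-3,7-dimethylocta-2,6-dien-1-yl]-4-methoxyphenyl}prop-2-enoic acid (CNP0206859.1), via mixed anhydride 18 (not isolated)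
Conditions: Ac2O (3 equiv), pyridine, DMAP (0.1 equiv), CH2Cl2, 0 °C to rt; then H2O–THF, rt, 2 h; aq. citric acid work-up
Reagents that add atoms: acetic anhydride, SMILES CC(=O)OC(C)=O
Why: DMAP-catalysed O-acetylation of the secondary alcohol, during which the carboxyl group is converted into the mixed acetic anhydride 18 that water then cleaves at the more electrophilic acetyl carbonyl, leaving the secondary acetate and C4' unchanged.

**Compound list**

1 | 4-(allyloxy)benzaldehyde | C=CCOc1ccc(C=O)cc1 | starting material
2 | 6-allyl-4-formylcyclohexa-2,4-dien-1-one (Claisen dienone, racemic) | C=CCC1C=C(C=O)C=CC1=O | intermediate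
3 | 3-allyl-4-hydroxybenzaldehyde | C=CCc1cc(C=O)ccc1O | intermediate
4 | 3-allyl-4-methoxybenzaldehyde | C=CCc1cc(C=O)ccc1OC | intermediate
5 | 2-(3-allyl-4-methoxyphenyl)-1,3-dioxolane | C=CCc1cc(C2OCCO2)ccc1OC | intermediate
6 | isopropenylboronic acid pinacol ester | C=C(C)B1OC(C)(C)C(C)(C)O1 | starting material
7 | 2-[(Z)-4-[5-(1,3-dioxolan-2-yl)-2-methoxyphenyl]but-2-en-2-yl]-4,4,5,5-tetramethyl-1,3,2-dioxaborolane | COc1ccc(C2OCCO2)cc1C/C=C(\C)B1OC(C)(C)C(C)(C)O1 | intermediate
8 | 4-methylpent-3-en-1-ol | CC(C)=CCCO | starting material
9 | 4-methylpent-3-en-1-yl N,N-diisopropylcarbamate | CC(C)=CCCOC(=O)N(C(C)C)C(C)C | intermediate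
10 | (S)-1-lithio-4-methylpent-3-en-1-yl N,N-diisopropylcarbamate (as its (–)-sparteine complex) | CC(C)=CC[C@H]([Li])OC(=O)N(C(C)C)C(C)C | intermediate
11 | lithium boronate complex of 10 with 7 (tetracoordinate boron bearing pinacolate, the alkenyl group and the carbamoyloxy-substituted C4') | CC(C)=CC[C@@H](OC(=O)N(C(C)C)C(C)C)[B-]1(OC(C)(C)C(C)(C)O1)/C(C)=C/Cc1cc(C2OCCO2)ccc1OC.[Li+] | intermediate
12 | 2-[(2E,4R)-1-[5-(1,3-dioxolan-2-yl)-2-methoxyphenyl]-3,7-dimethylocta-2,6-dien-4-yl]-4,4,5,5-tetramethyl-1,3,2-dioxaborolane | COc1ccc(C2OCCO2)cc1C/C=C(\C)[C@@H](CC=C(C)C)B1OC(C)(C)C(C)(C)O1 | intermediate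
13 | (2E,4R)-1-[5-(1,3-dioxolan-2-yl)-2-methoxyphenyl]-3,7-dimethylocta-2,6-dien-4-ol | COc1ccc(C2OCCO2)cc1C/C=C(\C)[C@@H](CC=C(C)C)O | intermediate
14 | 3-[(2E,4R)-4-hydroxy-3,7-dimethylocta-2,6-dien-1-yl]-4-methoxybenzaldehyde | COc1ccc(C=O)cc1C/C=C(\C)[C@@H](CC=C(C)C)O | intermediate
15 | malonic acid | O=C(O)CC(=O)O | starting material
16 | 2-{3-[(2E,4R)-4-hydroxy-3,7-dimethylocta-2,6-dien-1-yl]-4-methoxybenzylidene}malonic acid | COc1ccc(C=C(C(=O)O)C(=O)O)cc1C/C=C(\C)[C@@H](CC=C(C)C)O | intermediate
17 | (E)-3-{3-[(2E,4R)-4-hydroxy-3,7-dimethylocta-2,6-dien-1-yl]-4-methoxyphenyl}prop-2-enoic acid | COc1ccc(/C=C/C(=O)O)cc1C/C=C(\C)[C@@H](CC=C(C)C)O | intermediate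
18 | acetic (E)-3-{3-[(2E,4R)-4-acetoxy-3,7-dimethylocta-2,6-dien-1-yl]-4-methoxyphenyl}prop-2-enoic anhydride | COc1ccc(/C=C/C(=O)OC(C)=O)cc1C/C=C(\C)[C@@H](CC=C(C)C)OC(C)=O | intermediate
19 | (E)-3-{3-[(2E,4R)-4-acetoxy-3,7-dimethylocta-2,6-dien-1-yl]-4-methoxyphenyl}prop-2-enoic acid (CNP0206859.1) | COc1ccc(/C=C/C(=O)O)cc1C/C=C(\C)[C@@H](CC=C(C)C)OC(C)=O | target

**Step count and risks**

Total step count: 10. Longest linear sequence: 9 steps (steps 1–4 and 6–10, from compound 1). Step 5 is the one-step side branch to carbamate 9.

The three steps most likely to fail: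

1. Step 6 (lithiation–borylation).
 - What may go wrong: incomplete or poorly enantioselective deprotonation of the homoallylic carbamate; proton transfer from the doubly activated C1' methylene of the boronate in place of ate-complex formation; a sluggish 1,2-shift from the α-methylalkenyl ate complex; or Lewis-acid opening of the dioxolane during the MgBr2-promoted warm-up.
 - Fallback (normal polarity, C3' as the nucleophile and C4' as a carbonyl carbon): it sets out from alkenyl boronate 7 and alcohol 8 and comes back to the route at alcohol 13. Boronate 7 is converted with retention of geometry into the (E)-alkenyl iodide F1 (NaOH, then I2, THF–H2O, 0 °C). Alcohol 8 is oxidised with Dess–Martin periodinane (NaHCO3 buffer, CH2Cl2, 0 °C) to 4-methylpent-3-enal F2, which is used at once as a cold solution. Nozaki–Hiyama–Kishi coupling of F1 with F2 (CrCl2, catalytic NiCl2, DMSO, rt) tolerates the enolisable β,γ-unsaturated aldehyde and should give the racemic allylic alcohol F3. Buffered Dess–Martin oxidation then gives the enone F4. F4 is reduced without delay with catecholborane and (S)-1-methyl-3,3-diphenyltetrahydro-1H,3H-pyrrolo[1,2-c][1,3,2]oxazaborole at –78 °C in toluene. This is the CBS catalyst enantiomer that gives (R)-1-phenylethanol from acetophenone, and here the alkenyl group is the large substituent, so the (R)-alcohol 13 is expected.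

2. Step 4 (cross-metathesis).
 - What may go wrong: ruthenium-hydride-mediated migration of the allyl double bond into conjugation with the arene; homodimerisation of 5; slow turnover with the 1,1-disubstituted vinyl boronate; or incomplete control of the alkene geometry.
 - Fallback (C2'=C3' by carbonyl olefination, C4' by reagent-controlled allylation, no boron at C3'): it sets out from allylarene 5 and comes back to the route at alcohol 13. Lemieux–Johnson cleavage of 5 (OsO4 cat., NaIO4, 2,6-lutidine, dioxane–H2O) gives the arylacetaldehyde F5. Wittig reaction with the stabilised ylide 2-(triphenylphosphoranylidene)propanal (toluene, 80 °C) gives the (E)-2-methyl enal F6 with ArCH2 cis to methyl. Brown allylation of F6 uses the B-allyldiisopinocampheylborane enantiomer prepared from (–)-α-pinene, which delivers allyl to the Re face of the aldehyde (Et2O, –78 °C, then NaOH and H2O2), and should give the (R)-homoallylic alcohol F7. Cross-metathesis of the terminal alkene of F7 with 2-methylbut-2-ene (second-generation Grubbs catalyst, rt) turns the allyl group into the 3-methylbut-2-enyl group and delivers 13; the trisubstituted C2'=C3' alkene is inert under these conditions.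

3. Step 10 (acetylation of the hydroxy acid).
 - What may go wrong: acylation at the carboxyl group outpacing that of the hindered secondary allylic alcohol, so that forcing conditions and the aqueous stage erode the acetate; or incomplete cleavage of the mixed anhydride.
 - Fallback (the acetate is installed before the carboxylic acid exists): it sets out from hydroxy aldehyde 14 and comes back to the route at target 19. Aldehyde 14 is acetylated (Ac2O, pyridine, catalytic DMAP, CH2Cl2) to the acetoxy aldehyde F8. Knoevenagel–Doebner condensation of F8 with malonic acid 15 (pyridine, piperidine 0.1 equiv, 80 °C) should give 19 directly, via the arylidene malonic acid F9 and loss of CO2. The secondary acetate should survive because the amine is present only as its malonate salt.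

**Further compounds**

F1 | step 6 | 2-{3-[(E)-3-iodobut-2-en-1-yl]-4-methoxyphenyl}-1,3-dioxolane | COc1ccc(C2OCCO2)cc1C/C=C(\C)I
F2 | step 6 | 4-methylpent-3-enal | CC(C)=CCC=O
F3 | step 6 | racemic (E)-1-[5-(1,3-dioxolan-2-yl)-2-methoxyphenyl]-3,7-dimethylocta-2,6-dien-4-ol | COc1ccc(C2OCCO2)cc1C/C=C(\C)C(O)CC=C(C)C
F4 | step 6 | (E)-1-[5-(1,3-dioxolan-2-yl)-2-methoxyphenyl]-3,7-dimethylocta-2,6-dien-4-one | COc1ccc(C2OCCO2)cc1C/C=C(\C)C(=O)CC=C(C)C
F5 | step 4 | 2-[5-(1,3-dioxolan-2-yl)-2-methoxyphenyl]acetaldehyde | COc1ccc(C2OCCO2)cc1CC=O
F6 | step 4 | (E)-4-[5-(1,3-dioxolan-2-yl)-2-methoxyphenyl]-2-methylbut-2-enal | COc1ccc(C2OCCO2)cc1C/C=C(\C)C=O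
F7 | step 4 | (2E,4R)-1-[5-(1,3-dioxolan-2-yl)-2-methoxyphenyl]-3-methylhepta-2,6-dien-4-ol | COc1ccc(C2OCCO2)cc1C/C=C(\C)[C@@H](CC=C)O
F8 | step 10 | 3-[(2E,4R)-4-acetoxy-3,7-dimethylocta-2,6-dien-1-yl]-4-methoxybenzaldehyde | COc1ccc(C=O)cc1C/C=C(\C)[C@@H](CC=C(C)C)OC(C)=O
F9 | step 10 | 2-{3-[(2E,4R)-4-acetoxy-3,7-dimethylocta-2,6-dien-1-yl]-4-methoxybenzylidene}malonic acid | COc1ccc(C=C(C(=O)O)C(=O)O)cc1C/C=C(\C)[C@@H](CC=C(C)C)OC(C)=O
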